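A small charge of starting material is the first setting I would turn, and the two flasks asked about, ochre and grey, differ in that charge and in the partner charge.

| flask | starting material | partner | temperature | remark | time |
|---|---|---|---|---|---|
| maple | 3.4 mM | 6 mM | 35 °C | run made earlier |  |
| oak | 13 mM | 6 mM | 46 °C | run made earlier |  |
| elm | 10 mM | 3.6 mM | 35 °C | run made earlier |  |
| ochre | 10 mM | 6.00 mM | 40 °C |  | 15 min |
| grey | 2.5 mM | 3.00 mM | 40 °C |  | 15 min |

| run | time / min | product / % | starting material / % |
|---|---|---|---|
| maple | 0.833 | 6.4 | 93.2 |
| maple | 1.33 | 10.6 | 89.5 |
| maple | 2.50 | 18.7 | 80.7 |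
| maple | 4.00 | 28.2 | 72.3 |
| maple | 6.00 | 38.4 | 61.8 |
| maple | 10.0 | 54.0 | 45.4 |
| oak | 2.00 | 28.5 | 71.5 |
| oak | 4.00 | 40.9 | 58.9 |
| oak | 5.00 | 44.2 | 55.7 |
| oak | 8.00 | 45.5 | 54.2 |
| oak | 10.0 | 45.2 | 54.5 |
| elm | 2.00 | 12.1 | 89.0 |
| elm | 4.00 | 20.0 | 80.4 |
| elm | 6.00 | 25.6 | 73.3 |
| elm | 8.00 | 30.1 | 70.1 |
| elm | 10.0 | 33.1 | 66.9 |

(standard deviation of a reading: 0.3 percentage points)



- the flask that ends with the higher amount of product, in percent of the starting material charged, or "neither" when 2 percentage points or less lies between them (ochre / grey / neither)
- final product, as a percentage of the starting material charged, in ochre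
- final product, as a percentage of the starting material charged, in grey

The oak run levels off at 45.5% of 13 mM, that is 5.92 mM of product against 6 mM of partner charged, so I read one partner used per product formed. Ochre's 60.0% is then the partner charge divided by the starting material charge, the product that partner can pay for as a percentage of the starting material charged: its ceiling, with partner as the limiting reagent.

Turning the starting material down to grey's 2.5 mM, with partner at 3.00 mM, lifts the ceiling to 120%, past the whole charge, so on paper grey is held back by the clock instead. Turning the partner down should lower the ceiling, and I expect it to slow the flask as well: after 10.0 min at 35 °C, elm, with 3.6 mM of partner and 10 mM of starting material, reads 33.1% under its ceiling of 36.0%, while maple, with 6 mM of partner and 3.4 mM of starting material, reads 54.0%, so this comparison moves both charges at once. Temperature does not enter the ceiling, and I expect it to move the clock. Counting lifetimes, the time for the starting material to fall by a factor of e if its decline is taken as first order, I read 12.7 min in maple at 35 °C and 5.96 min in oak, about half at 46 °C, though oak also carries 13 mM of starting material against maple's 3.4 mM, so this factor mixes two settings. Time then asks whether grey passes ochre's ceiling within 15 min, which takes a lifetime of 16.4 min or shorter. Elm's first reading gives 17.2 min at 35 °C, and grey has less partner, at 3.00 mM against elm's 3.6 mM, but stands at 40 °C, so I expect grey on top, by a modest distance, and ochre close under its ceiling.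

The forecast names grey, with 58.7% in ochre and 69% in grey, and reads from oak that “the partner is consumed 1:1 and caps the yield”. My reckoning gives the same side but no figure for grey.

    starting material + partner → product, rate k1*[starting material]*[partner]^0.5 (k = 1.70 M⁻⁰·⁵ min⁻¹, Ea = 67.0 kJ mol⁻¹)
    partner → decomposed reagent (k = 0.00440 min⁻¹, Ea = 90.0 kJ mol⁻¹)
    (constants at 40 °C)

Grey ends higher, at 66.6% against 58.8% in ochre. Ochre stands 1.2 percentage points under its ceiling at 15.0 min, with 0.108 mM of decomposed reagent formed and 0.196% of its partner charge left. Left to 150 min, ochre still holds 58.9%, under the ceiling of 60.0%, while grey, whose ceiling of 120% lies past its whole charge, reaches 99.5%.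

The readings stem from a simulated flask from invented constants, noise included.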